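**Retrosynthetic overview**
1. Side chain last: C13–C14 by Stille vinylation of a (12Z)-13-iodoalkene, C12=C13 by an iodoethylidene Wittig reaction on a C12 aldehyde.
2. Ring B oxygens from a C7 ketone: 7-OAc by reduction and acetylation, 6-O and 8-O by two Rubottom oxidations; H5 and H9 by Li/NH3 reduction of a 5,8-dien-7-one.
3. Key disconnection C1–C10: ring B (C5–C10), with oxygen at C7 para to the quaternary C10, methyl groups on C8 and C10 and the side chain on C9, is the substitution pattern of a phenol. Ring A (C1–C5, gem-dimethyl C4) is closed onto C10 by enantioselective para-alkylative dearomatisation, and only this closure makes C10 stereogenic.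
4. The phenol comes from 2,6-dimethylphenylacetic acid: acylation at C5 with 4-chlorobutanoyl chloride, gem-dimethylation (C4), bromination/borylation/oxidation at C7, blocking bromine at C6.
5. Ring order: ring B is the aromatic ring from the start; ring A is formed in the key step.

Key step: step 10

Remark: labdane numbering is used for all compounds. "C20 face" is the face of the decalin that carries the C10 methyl; "opposite face" is the other one. In the target, H5, 6-OH, H7, 8-OH and H9 lie on the opposite face; C17, 7-OAc and C11 lie on the C20 face.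

Of the pseudoenantiomeric cinchonidine- and cinchonine-derived catalysts, the one that delivers the (10S) dienone is used in the key step.

**Step 1**
Reactants: 1 2,6-dimethylphenylacetic acid
Product: 2 methyl 2-(2,6-dimethylphenyl)acetate
Conditions: MeOH, cat. H2SO4, reflux
Reagents that add atoms: methanol, CO
Why: Fischer esterification masks the future C11–C12 unit as an ester that tolerates AlCl3 and TiCl4 in the next two steps.

**Step 2**
Reactants: 2 methyl 2-(2,6-dimethylphenyl)acetate; 3 4-chlorobutanoyl chloride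
Product: 4 methyl 2-[3-(4-chlorobutanoyl)-2,6-dimethylphenyl]acetate
Conditions: AlCl3 (2.5 equiv), CH2Cl2, 0 °C to rt
Reagents that add atoms: 4-chlorobutanoyl chloride (3), ClCCCC(=O)Cl
Why: Friedel–Crafts acylation should enter one of the two equivalent positions ortho to one methyl and para to the other, as with 1,2,3-trialkylbenzenes, because the remaining position is meta to both methyl groups.

**Step 3**
Reactants: 4 methyl 2-[3-(4-chlorobutanoyl)-2,6-dimethylphenyl]acetate; 5 dimethylzinc
Product: 6 methyl 2-[3-(5-chloro-2-methylpentan-2-yl)-2,6-dimethylphenyl]acetate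
Conditions: Me2Zn, TiCl4 (Me2TiCl2 formed in the flask), CH2Cl2, −40 to 0 °C
Reagents that add atoms: dimethylzinc (5), C[Zn]C
Why: Geminal dimethylation of the aryl ketone with Me2TiCl2 (methyl addition, ionisation to the tertiary benzylic cation, second methyl transfer) builds the quaternary C4 in one operation and leaves the ester and the primary chloride untouched.

**Step 4**
Reactants: 6 methyl 2-[3-(5-chloro-2-methylpentan-2-yl)-2,6-dimethylphenyl]acetate
Product: 7 methyl 2-[3-bromo-5-(5-chloro-2-methylpentan-2-yl)-2,6-dimethylphenyl]acetate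
Conditions: NBS, cat. CF3CO2H, MeCN, rt, dark
Reagents that add atoms: N-bromosuccinimide, O=C1CCC(=O)N1Br
Why: Electrophilic aromatic bromination should take the free position next to a methyl group (ortho to one methyl, para to the other) and not the one beside the tertiary alkyl group, and no Lewis acid is present that could close the chloroalkyl chain onto the ring.

**Step 5**
Reactants: 7 methyl 2-[3-bromo-5-(5-chloro-2-methylpentan-2-yl)-2,6-dimethylphenyl]acetate
Product: 8 2-[3-bromo-5-(5-chloro-2-methylpentan-2-yl)-2,6-dimethylphenyl]ethanol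
Conditions: i-Bu2AlH (2.5 equiv), CH2Cl2, −78 to 0 °C; aq. potassium sodium tartrate
Reagents that add atoms: none
Why: Hydride reduction of the ester with i-Bu2AlH gives the primary alcohol and does not touch the aryl bromide or the alkyl chloride.

**Step 6**
Reactants: 8 2-[3-bromo-5-(5-chloro-2-methylpentan-2-yl)-2,6-dimethylphenyl]ethanol
Product: 9 {2-[3-bromo-5-(5-chloro-2-methylpentan-2-yl)-2,6-dimethylphenyl]ethoxy}triethylsilane
Conditions: Et3SiCl, imidazole, CH2Cl2, 0 °C to rt
Reagents that add atoms: chlorotriethylsilane, CC[Si](CC)(CC)Cl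
Why: Silylation of the primary alcohol gives a triethylsilyl ether that withstands the basic, reducing and oxidising steps ahead and can later be oxidised directly at C12.

**Step 7**
Reactants: 9 {2-[3-bromo-5-(5-chloro-2-methylpentan-2-yl)-2,6-dimethylphenyl]ethoxy}triethylsilane
Product: 11 5-(5-chloro-2-methylpentan-2-yl)-2,4-dimethyl-3-[2-(triethylsilyloxy)ethyl]phenol, via aryl pinacol boronate 10 (not isolated)
Conditions: B2pin2, KOAc, Pd(dppf)Cl2 (5 mol %), 1,4-dioxane, 90 °C; then NaBO3·4H2O, THF/H2O, rt
Reagents that add atoms: bis(pinacolato)diboron, CC1(C)OB(OC1(C)C)B1OC(C)(C)C(C)(C)O1 (boron of 10); sodium perborate tetrahydrate, [Na+].[Na+].O[B-]1(O)OO[B-](O)(O)OO1 (oxygen of 11)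
Why: Miyaura borylation of the aryl bromide followed by mild perborate oxidation of the C–B bond installs the C7 oxygen without a strong Lewis acid or strong base that could engage the chloroalkyl chain.

**Step 8**
Reactants: 11 5-(5-chloro-2-methylpentan-2-yl)-2,4-dimethyl-3-[2-(triethylsilyloxy)ethyl]phenol
Product: 12 2-bromo-3-(5-chloro-2-methylpentan-2-yl)-4,6-dimethyl-5-[2-(triethylsilyloxy)ethyl]phenol
Conditions: NBS, CH2Cl2, −20 to 0 °C
Reagents that add atoms: N-bromosuccinimide, O=C1CCC(=O)N1Br
Why: Electrophilic bromination of the phenol can only substitute the single free ring position, ortho to OH (C6), since the other ortho carbon and the para carbon carry methyl groups.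

**Step 9**
Reactants: 12 2-bromo-3-(5-chloro-2-methylpentan-2-yl)-4,6-dimethyl-5-[2-(triethylsilyloxy)ethyl]phenol
Product: 13 2-bromo-3-(5-iodo-2-methylpentan-2-yl)-4,6-dimethyl-5-[2-(triethylsilyloxy)ethyl]phenol
Conditions: NaI, NaHCO3, acetone, reflux
Reagents that add atoms: sodium iodide, [Na+].[I-]
Why: Finkelstein exchange at the unhindered primary carbon gives the iodide under neutral conditions in which the un-ionised phenol does not cyclise.

**Step 10**
Reactants: 13 2-bromo-3-(5-iodo-2-methylpentan-2-yl)-4,6-dimethyl-5-[2-(triethylsilyloxy)ethyl]phenol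
Product: 14 (10S)-6-bromo-12-(triethylsilyloxy)-13,14,15,16-tetranorlabda-5,8-dien-7-one
Conditions: N-(9-anthracenylmethyl)-O-allylcinchonidinium or -cinchoninium bromide (10 mol %, pseudoenantiomer that gives the 10S dienone), CsOH·H2O (3 equiv), toluene/CH2Cl2 7:3, 0.01 M, −40 °C
Reagents that add atoms: none
Why: Proposed new method: the phenolate of 13 is carried into the organic phase as a tight ion pair with the chiral ammonium cation and attacks the primary iodide carbon C1 through its para carbon C10 in an intramolecular SN2 displacement; the closest known reaction types are the racemic base-mediated intramolecular para-alkylation of phenolates to fused cyclohexa-2,5-dienones and chiral phase-transfer alkylative dearomatisation of naphthols. Ring A closes in a 6-exo-tet mode, helped by the gem-dimethyl group at C4 and by relief of the crowding of the tertiary alkyl group between bromine and the C10 methyl. The single new stereocentre, quaternary C10, is controlled by the catalyst: the cation covers one enantiotopic face of the planar phenolate, so the tether must come in over the other face. The step needs para- rather than ortho-C-alkylation and no O-alkylation: bromine occupies C6, the only other nucleophilic carbon within reach, which is thereby hindered, deactivated and unable to rearomatise, and the meta-attached tether cannot reach oxygen. Low temperature, solid base and high dilution are chosen to keep the uncatalysed racemic pathway and intermolecular alkylation slow.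

**Step 11**
Reactants: 14 (10S)-6-bromo-12-(triethylsilyloxy)-13,14,15,16-tetranorlabda-5,8-dien-7-one
Product: 15 12-(triethylsilyloxy)-13,14,15,16-tetranorlabdan-7-one (trans-fused; H5 and H9 on the opposite face; C17 drawn equatorial, either C8 epimer serves)
Conditions: Li (10 equiv), t-BuOH (4 equiv), NH3/THF, −78 to −33 °C; isoprene, then NH4Cl
Reagents that add atoms: none
Why: Dissolving-metal (Birch-type) reduction should cleave the vinylic C–Br bond and saturate both enone double bonds whichever is attacked first, with each β-carbanion protonated on the face opposite C20 (axially at C5 to give the trans ring fusion, and at C9), and should stop at the ketone enolate once the alcohol is consumed.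

**Step 12**
Reactants: 15 12-(triethylsilyloxy)-13,14,15,16-tetranorlabdan-7-one
Product: 17 8,12-bis(triethylsilyloxy)-13,14,15,16-tetranorlabdan-7-one (8-O equatorial on the opposite face; C17 axial), via C7=C8 triethylsilyl enol ether 16 (not isolated)
Conditions: Et3SiCl, NaI, Et3N, MeCN, rt to 50 °C; then mCPBA, NaHCO3, CH2Cl2, −20 °C
Reagents that add atoms: chlorotriethylsilane, CC[Si](CC)(CC)Cl; mCPBA, OOC(=O)c1cccc(Cl)c1
Why: Silylation under equilibrating conditions should give the more substituted C7=C8 silyl enol ether, and Rubottom oxidation should epoxidise it from the face opposite the axial C20 methyl with silyl migration to the new oxygen, which sets C8 with oxygen equatorial and C17 axial.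

**Step 13**
Reactants: 17 8,12-bis(triethylsilyloxy)-13,14,15,16-tetranorlabdan-7-one
Product: 19 6,8,12-tris(triethylsilyloxy)-13,14,15,16-tetranorlabdan-7-one (6-O equatorial on the opposite face), via C6=C7 triethylsilyl enol ether 18 (not isolated)
Conditions: LiN(i-Pr)2, THF, −78 to −40 °C; Et3SiCl, −78 to 0 °C; then mCPBA, NaHCO3, CH2Cl2, −20 °C
Reagents that add atoms: chlorotriethylsilane, CC[Si](CC)(CC)Cl; mCPBA, OOC(=O)c1cccc(Cl)c1
Why: C6 is now the only enolisable position, and Rubottom oxidation of its silyl enol ether should occur from the face opposite C20 and the axial C4 methyl, placing the 6-oxygen equatorial.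

**Step 14**
Reactants: 19 6,8,12-tris(triethylsilyloxy)-13,14,15,16-tetranorlabdan-7-one
Product: 20 6,8,12-tris(triethylsilyloxy)-13,14,15,16-tetranorlabdan-7-ol (7-OH equatorial on the C20 face)
Conditions: NaBH4, MeOH/THF, −20 to 0 °C; NH4Cl quench
Reagents that add atoms: none
Why: Borohydride reduction should deliver hydride along the axial trajectory on the opposite face, the C20 face being screened by the axial C17 methyl, to give the equatorial 7-alcohol trans to both neighbouring oxygens, while the low temperature suppresses silyl migration.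

**Step 15**
Reactants: 20 6,8,12-tris(triethylsilyloxy)-13,14,15,16-tetranorlabdan-7-ol; 21 acetic anhydride
Product: 22 6,8,12-tris(triethylsilyloxy)-13,14,15,16-tetranorlabdan-7-yl acetate
Conditions: Ac2O, DMAP, pyridine, CH2Cl2, rt to 40 °C
Reagents that add atoms: acetic anhydride (21), CC(=O)OC(C)=O
Why: DMAP-catalysed acylation acetylates the only free hydroxyl group, so the 7-acetate is placed without relying on selectivity among the three ring oxygens.

**Step 16**
Reactants: 22 6,8,12-tris(triethylsilyloxy)-13,14,15,16-tetranorlabdan-7-yl acetate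
Product: 23 12-oxo-6,8-bis(triethylsilyloxy)-13,14,15,16-tetranorlabdan-7-yl acetate
Conditions: (COCl)2 (4 equiv), DMSO (8 equiv), CH2Cl2, −78 to −40 °C; Et3N, −78 °C to rt
Reagents that add atoms: none
Why: Under Swern conditions a primary triethylsilyl ether is cleaved by the chlorosulfonium salt and oxidised directly to the aldehyde, while the hindered secondary and tertiary triethylsilyl ethers stay, so the 8-oxygen remains masked and no lactol can form.

**Step 17**
Reactants: 23 12-oxo-6,8-bis(triethylsilyloxy)-13,14,15,16-tetranorlabdan-7-yl acetate; 24 ethyltriphenylphosphonium iodide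
Product: 25 (12Z)-13-iodo-6,8-bis(triethylsilyloxy)-14,15-dinorlabd-12-en-7-yl acetate
Conditions: 24, n-BuLi, THF, 0 °C; I2, −78 °C; NaN(SiMe3)2, −20 °C; then 23, −78 °C
Reagents that add atoms: ethyltriphenylphosphonium iodide (24), CC[P+](c1ccccc1)(c1ccccc1)c1ccccc1.[I-]; iodine, II
Why: The α-iodoalkylidene Wittig olefination (Stork–Zhao type) of an aliphatic aldehyde should give the (Z)-2-iodoalkene under kinetic control, with iodine cis to C11, at a temperature at which the acetate is not attacked.

**Step 18**
Reactants: 25 (12Z)-13-iodo-6,8-bis(triethylsilyloxy)-14,15-dinorlabd-12-en-7-yl acetate; 26 tributyl(vinyl)stannane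
Product: 27 (12Z)-6,8-bis(triethylsilyloxy)labda-12,14-dien-7-yl acetate
Conditions: Pd(PPh3)4 (5 mol %), CuI (10 mol %), DMF, rt to 40 °C
Reagents that add atoms: tributyl(vinyl)stannane (26), C=C[Sn](CCCC)(CCCC)CCCC
Why: Stille coupling replaces iodine by vinyl with retention of the alkene geometry under neutral conditions that spare the acetate, giving the (12Z)-diene.

**Step 19**
Reactants: 27 (12Z)-6,8-bis(triethylsilyloxy)labda-12,14-dien-7-yl acetate
Product: 28 (5R,6S,7R,8R,9S,10R,12Z)-6,8-dihydroxylabda-12,14-dien-7-yl acetate (CNP0225877.2)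
Conditions: HF·pyridine, pyridine, THF, 0 °C to rt
Reagents that add atoms: none
Why: Buffered fluoride desilylation should remove both triethylsilyl groups without acid strong enough to cyclise the 8-hydroxy diene and without base that would shift the acetate to O6.

**Compound list**
1 | 2,6-dimethylphenylacetic acid | Cc1cccc(C)c1CC(=O)O | starting material
2 | methyl 2-(2,6-dimethylphenyl)acetate | COC(=O)Cc1c(C)cccc1C | intermediate
3 | 4-chlorobutanoyl chloride | ClCCCC(=O)Cl | starting material
4 | methyl 2-[3-(4-chlorobutanoyl)-2,6-dimethylphenyl]acetate | COC(=O)Cc1c(C)ccc(C(=O)CCCCl)c1C | intermediate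
5 | dimethylzinc | C[Zn]C | starting material
6 | methyl 2-[3-(5-chloro-2-methylpentan-2-yl)-2,6-dimethylphenyl]acetate | COC(=O)Cc1c(C)ccc(C(C)(C)CCCCl)c1C | intermediate
7 | methyl 2-[3-bromo-5-(5-chloro-2-methylpentan-2-yl)-2,6-dimethylphenyl]acetate | COC(=O)Cc1c(C)c(Br)cc(C(C)(C)CCCCl)c1C | intermediate
8 | 2-[3-bromo-5-(5-chloro-2-methylpentan-2-yl)-2,6-dimethylphenyl]ethanol | OCCc1c(C)c(Br)cc(C(C)(C)CCCCl)c1C | intermediate
9 | {2-[3-bromo-5-(5-chloro-2-methylpentan-2-yl)-2,6-dimethylphenyl]ethoxy}triethylsilane | CC[Si](CC)(CC)OCCc1c(C)c(Br)cc(C(C)(C)CCCCl)c1C | intermediate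
10 | 2-{5-(5-chloro-2-methylpentan-2-yl)-2,4-dimethyl-3-[2-(triethylsilyloxy)ethyl]phenyl}-4,4,5,5-tetramethyl-1,3,2-dioxaborolane | CC[Si](CC)(CC)OCCc1c(C)c(B2OC(C)(C)C(C)(C)O2)cc(C(C)(C)CCCCl)c1C | intermediate
11 | 5-(5-chloro-2-methylpentan-2-yl)-2,4-dimethyl-3-[2-(triethylsilyloxy)ethyl]phenol | CC[Si](CC)(CC)OCCc1c(C)c(O)cc(C(C)(C)CCCCl)c1C | intermediate
12 | 2-bromo-3-(5-chloro-2-methylpentan-2-yl)-4,6-dimethyl-5-[2-(triethylsilyloxy)ethyl]phenol | CC[Si](CC)(CC)OCCc1c(C)c(O)c(Br)c(C(C)(C)CCCCl)c1C | intermediate
13 | 2-bromo-3-(5-iodo-2-methylpentan-2-yl)-4,6-dimethyl-5-[2-(triethylsilyloxy)ethyl]phenol | CC[Si](CC)(CC)OCCc1c(C)c(O)c(Br)c(C(C)(C)CCCI)c1C | intermediate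
14 | (10S)-6-bromo-12-(triethylsilyloxy)-13,14,15,16-tetranorlabda-5,8-dien-7-one | CC[Si](CC)(CC)OCCC1=C(C)C(=O)C(Br)=C2C(C)(C)CCC[C@]21C | intermediate
15 | 12-(triethylsilyloxy)-13,14,15,16-tetranorlabdan-7-one, trans-fused, H5 and H9 on the opposite face, C17 equatorial | CC[Si](CC)(CC)OCC[C@@H]1[C@@H](C)C(=O)C[C@@H]2C(C)(C)CCC[C@]21C | intermediate
16 | 7,12-bis(triethylsilyloxy)-13,14,15,16-tetranorlabd-7-ene (C7=C8 silyl enol ether) | CC[Si](CC)(CC)OCC[C@@H]1C(C)=C(O[Si](CC)(CC)CC)C[C@@H]2C(C)(C)CCC[C@]21C | intermediate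
17 | 8,12-bis(triethylsilyloxy)-13,14,15,16-tetranorlabdan-7-one, 8-O on the opposite face | CC[Si](CC)(CC)OCC[C@@H]1[C@@](C)(O[Si](CC)(CC)CC)C(=O)C[C@@H]2C(C)(C)CCC[C@]21C | intermediate
18 | 7,8,12-tris(triethylsilyloxy)-13,14,15,16-tetranorlabd-6-ene (C6=C7 silyl enol ether) | CC[Si](CC)(CC)OCC[C@@H]1[C@@](C)(O[Si](CC)(CC)CC)C(O[Si](CC)(CC)CC)=C[C@@H]2C(C)(C)CCC[C@]21C | intermediate
19 | 6,8,12-tris(triethylsilyloxy)-13,14,15,16-tetranorlabdan-7-one, 6-O and 8-O on the opposite face | CC[Si](CC)(CC)OCC[C@@H]1[C@@](C)(O[Si](CC)(CC)CC)C(=O)[C@@H](O[Si](CC)(CC)CC)[C@@H]2C(C)(C)CCC[C@]21C | intermediate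
20 | 6,8,12-tris(triethylsilyloxy)-13,14,15,16-tetranorlabdan-7-ol, 7-OH on the C20 face | CC[Si](CC)(CC)OCC[C@@H]1[C@@](C)(O[Si](CC)(CC)CC)[C@H](O)[C@@H](O[Si](CC)(CC)CC)[C@@H]2C(C)(C)CCC[C@]21C | intermediate
21 | acetic anhydride | CC(=O)OC(C)=O | starting material
22 | 6,8,12-tris(triethylsilyloxy)-13,14,15,16-tetranorlabdan-7-yl acetate | CC[Si](CC)(CC)OCC[C@@H]1[C@@](C)(O[Si](CC)(CC)CC)[C@H](OC(C)=O)[C@@H](O[Si](CC)(CC)CC)[C@@H]2C(C)(C)CCC[C@]21C | intermediate
23 | 12-oxo-6,8-bis(triethylsilyloxy)-13,14,15,16-tetranorlabdan-7-yl acetate | O=CC[C@@H]1[C@@](C)(O[Si](CC)(CC)CC)[C@H](OC(C)=O)[C@@H](O[Si](CC)(CC)CC)[C@@H]2C(C)(C)CCC[C@]21C | intermediate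
24 | ethyltriphenylphosphonium iodide | CC[P+](c1ccccc1)(c1ccccc1)c1ccccc1.[I-] | starting material
25 | (12Z)-13-iodo-6,8-bis(triethylsilyloxy)-14,15-dinorlabd-12-en-7-yl acetate | I/C(C)=C\C[C@@H]1[C@@](C)(O[Si](CC)(CC)CC)[C@H](OC(C)=O)[C@@H](O[Si](CC)(CC)CC)[C@@H]2C(C)(C)CCC[C@]21C | intermediate
26 | tributyl(vinyl)stannane | C=C[Sn](CCCC)(CCCC)CCCC | starting material
27 | (12Z)-6,8-bis(triethylsilyloxy)labda-12,14-dien-7-yl acetate | C=C/C(C)=C\C[C@@H]1[C@@](C)(O[Si](CC)(CC)CC)[C@H](OC(C)=O)[C@@H](O[Si](CC)(CC)CC)[C@@H]2C(C)(C)CCC[C@]21C | intermediate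
28 | (5R,6S,7R,8R,9S,10R,12Z)-6,8-dihydroxylabda-12,14-dien-7-yl acetate | C=C/C(C)=C\C[C@@H]1[C@@](C)(O)[C@H](OC(C)=O)[C@@H](O)[C@@H]2C(C)(C)CCC[C@]21C | target

**Step count**
Total: 19 steps. Longest linear sequence: 19 steps (from 1).

**Steps most likely to fail**

Step 10. The intramolecular alkylation may run largely through phenolate that is not paired with the chiral cation, so that the two faces of C10 are poorly differentiated, and attack through C6 may compete. Fallback with known chemistry: 13 is cyclised with t-BuOK in t-BuOH/THF at rt, the established racemic base-mediated para-alkylation of a phenolate, to the racemic dienone F1. Preparative chromatography on a chiral stationary phase (amylose tris(3,5-dimethylphenylcarbamate)) then separates the unwanted (10R) enantiomer F2 from 14, where the route is rejoined.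

Step 11. The reduction may stop unevenly, leaving part of the material at the enone level or over-reducing the C7 carbonyl, so that a mixture of oxidation levels results. Fallback: 14 is reduced exhaustively (excess Li, EtOH, NH3/THF, −33 °C) to a single oxidation level, the saturated C7 carbinol F3. F3 is then oxidised with Dess–Martin periodinane (NaHCO3, CH2Cl2) to 15, where the route is rejoined.

Step 12. Under equilibrating silylation part of the enol ether may form toward C6, so that oxygen is introduced at the wrong α-carbon. Fallback: the order of the two oxidations is inverted under kinetic control. 15 is deprotonated with LiN(i-Pr)2 at −78 °C at the less substituted C6 and silylated to the C6=C7 triethylsilyl enol ether F4. Rubottom oxidation (mCPBA, NaHCO3) gives the 6-(triethylsilyloxy) ketone F5. A second deprotonation is then expected at C8, the α-carbon that bears no oxygen; silylation gives the C7=C8 triethylsilyl enol ether F6, and Rubottom oxidation of F6 gives 19, where the route is rejoined.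

**Further compounds**
F1 | step 10 | racemic 6-bromo-12-(triethylsilyloxy)-13,14,15,16-tetranorlabda-5,8-dien-7-one | CC[Si](CC)(CC)OCCC1=C(C)C(=O)C(Br)=C2C(C)(C)CCCC21C
F2 | step 10 | (10R)-6-bromo-12-(triethylsilyloxy)-13,14,15,16-tetranorlabda-5,8-dien-7-one | CC[Si](CC)(CC)OCCC1=C(C)C(=O)C(Br)=C2C(C)(C)CCC[C@@]21C
F3 | step 11 | 12-(triethylsilyloxy)-13,14,15,16-tetranorlabdan-7-ol, trans-fused, mixture of C7 and C8 epimers | CC[Si](CC)(CC)OCC[C@@H]1C(C)C(O)C[C@@H]2C(C)(C)CCC[C@]21C
F4 | step 12 | 7,12-bis(triethylsilyloxy)-13,14,15,16-tetranorlabd-6-ene | CC[Si](CC)(CC)OCC[C@@H]1[C@@H](C)C(O[Si](CC)(CC)CC)=C[C@@H]2C(C)(C)CCC[C@]21C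
F5 | step 12 | 6,12-bis(triethylsilyloxy)-13,14,15,16-tetranorlabdan-7-one, 6-O on the opposite face | CC[Si](CC)(CC)OCC[C@@H]1[C@@H](C)C(=O)[C@@H](O[Si](CC)(CC)CC)[C@@H]2C(C)(C)CCC[C@]21C
F6 | step 12 | 6,7,12-tris(triethylsilyloxy)-13,14,15,16-tetranorlabd-7-ene | CC[Si](CC)(CC)OCC[C@@H]1C(C)=C(O[Si](CC)(CC)CC)[C@@H](O[Si](CC)(CC)CC)[C@@H]2C(C)(C)CCC[C@]21C
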